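**Retrosynthetic overview**
- Target ⇒ Mitsunobu esterification of the C15 allylic alcohol with p-coumaric acid, itself from a Heck reaction of 4-iodophenol with acrylic acid.
- C15–OH ⇒ allylic oxidation of the C4 methyl; the C3=C4 alkene and trans ring fusion ⇒ reductive 1,3-transposition of a Δ4-3β-ol ⇒ ring-A enone.
- Acrylate ⇒ branched hydromethoxycarbonylation of a C7 ethynyl group; ring-A enone ⇒ auxiliary-controlled Michael addition to pent-1-en-3-one, then aldol, on a 2-methyl-5-alkynylcyclohexanone.
- Key step: that cyclohexanone ⇒ enantioselective ring-expanding alkynylation of 2-methylbicyclo[3.1.0]hexan-1-ol (cyclopentanone → cyclohexanone, the extra carbon from CH2I2).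
- Ring order: ring B first (five-membered ring enlarged to six), then ring A by annulation.

Assumption: operations run in one flask without isolation count as one step; eudesmane numbering is used for positions (C4 carries CH2O, C5/C10 are ring-fusion atoms, C7 carries the acrylate; ring A = C1–C5, C10; ring B = C5–C10).

**Step 1**
Reactants: 1 2-methylcyclopentan-1-one (racemic)
Product: 2 trimethyl[(5-methylcyclopent-1-en-1-yl)oxy]silane
Conditions: LDA, THF, −78 °C; then TMSCl, −78 °C → rt
Reagents that add atoms: chlorotrimethylsilane, C[Si](C)(C)Cl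
Why: Kinetic enolate formation at the unsubstituted α-carbon and O-silylation give the less substituted silyl enol ether; the methyl-bearing stereocentre is racemic and is erased in step 4.

**Step 2**
Reactants: 2 trimethyl[(5-methylcyclopent-1-en-1-yl)oxy]silane
Product: 4 2-methylbicyclo[3.1.0]hexan-1-ol (racemic; both diastereomers), via siloxycyclopropane 3 (not isolated)
Conditions: Zn–Cu couple, CH2I2, Et2O, reflux; pyridine, filter; then K2CO3 (5 mol%), MeOH, 0 °C
Reagents that add atoms: diiodomethane, ICI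
Why: Simmons–Smith cyclopropanation of the electron-rich enol ether followed by mild methanolysis of the O–Si bond gives the fused cyclopropanol; its relative configuration does not matter because both cyclopropane stereocentres are destroyed in step 3.

**Step 3**
Reactants: 4 2-methylbicyclo[3.1.0]hexan-1-ol; 5 ethynyltrimethylsilane
Product: 6 (5R)-2-methyl-5-[(trimethylsilyl)ethynyl]cyclohexan-1-one (C2 epimer mixture)
Conditions: Cu(MeCN)4PF6 (10 mol%), L* (12 mol%; quinine-derived N-(9-deoxy-epi-quinin-9-yl)-2-(diphenylphosphanyl)benzamide or its quinidine-derived pseudo-enantiomer, whichever gives 5R), Cs2CO3 (1.5 equiv), tert-butyl peroxybenzoate (1.2 equiv), 5 (1.5 equiv), Et2O, 0 °C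
Reagents that add atoms: none
Why: Proposed new method: the perester oxidises the ligand-bound monovalent copper acetylide, the resulting divalent copper alkoxide of 4 undergoes homolytic β-scission of the internal C1–C5 bond to give the ring-enlarged secondary 3-oxocyclohexyl radical, and this radical is captured by the chiral divalent copper acetylide and reductively eliminated from trivalent copper, forming the C(sp3)–C(sp) bond and the future C7 stereocentre (5R) regardless of the racemic C2 methyl; the closest known reaction types are the racemic silver- or copper-mediated ring-opening alkynylation of cyclopropanols and the copper-catalysed enantioconvergent radical Sonogashira-type coupling of secondary alkyl halides with cinchona-derived N,N,P ligands.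

**Step 4**
Reactants: 6 (5R)-2-methyl-5-[(trimethylsilyl)ethynyl]cyclohexan-1-one; 7 pent-1-en-3-one
Product: 10 (2S,5R)-2-methyl-2-(3-oxopentyl)-5-[(trimethylsilyl)ethynyl]cyclohexan-1-one, via ketimine 8 (not isolated), via Michael-adduct imine 9 (not isolated)
Conditions: (R)-1-phenylethylamine (1.05 equiv), TsOH (cat.), toluene, reflux, Dean–Stark; then 7, THF, 40 °C; then 10% aq AcOH, rt
Reagents that add atoms: none
Why: d'Angelo asymmetric Michael addition: the more substituted secondary enamine tautomer of the chiral imine adds to the enone on the face anti to the phenyl group, so the auxiliary sets the quaternary centre (2S, future C10) cis to the C7 substituent, as in the dihydrocarvone to α-cyperone precedent, and hydrolysis releases the amine.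

**Step 5**
Reactants: 10 (2S,5R)-2-methyl-2-(3-oxopentyl)-5-[(trimethylsilyl)ethynyl]cyclohexan-1-one
Product: 12 (4aS,7R)-7-ethynyl-1,4a-dimethyl-4,4a,5,6,7,8-hexahydronaphthalen-2(3H)-one, via desilylated diketone 11 (not isolated)
Conditions: NaOMe (0.3 equiv), MeOH, rt → 60 °C
Reagents that add atoms: none
Why: Intramolecular aldol condensation (second stage of the Robinson annulation) closes ring A as the tetrasubstituted enone while methoxide cleaves the alkynyl C–Si bond; neither stereocentre is epimerisable under these conditions.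

**Step 6**
Reactants: 12 (4aS,7R)-7-ethynyl-1,4a-dimethyl-4,4a,5,6,7,8-hexahydronaphthalen-2(3H)-one
Product: 13 methyl 2-[(2R,4aS)-4a,8-dimethyl-7-oxo-1,2,3,4,4a,5,6,7-octahydronaphthalen-2-yl]prop-2-enoate
Conditions: Pd(OAc)2 (1 mol%), 2-pyridyldiphenylphosphine (4 mol%), MeSO3H (4 mol%), CO (10 bar), MeOH, 45 °C
Reagents that add atoms: carbon monoxide, [C-]#[O+]; methanol, CO
Why: Palladium-catalysed Markovnikov (branched) hydromethoxycarbonylation of the terminal alkyne with the 2-pyridylphosphine/acid system gives the α-substituted acrylate directly and leaves the enone and both stereocentres untouched.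

**Step 7**
Reactants: 13 methyl 2-[(2R,4aS)-4a,8-dimethyl-7-oxo-1,2,3,4,4a,5,6,7-octahydronaphthalen-2-yl]prop-2-enoate
Product: 14 methyl 2-[(2R,4aS,7S)-7-hydroxy-4a,8-dimethyl-1,2,3,4,4a,5,6,7-octahydronaphthalen-2-yl]prop-2-enoate
Conditions: NaBH4, CeCl3·7H2O, MeOH, −78 → 0 °C
Reagents that add atoms: none
Why: Luche 1,2-reduction: hydride attacks the ketone from the α face, anti to the angular methyl, giving the pseudo-equatorial 3β (7S) allylic alcohol, and CeCl3 suppresses conjugate reduction of the enone and the acrylate.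

**Step 8**
Reactants: 14 methyl 2-[(2R,4aS,7S)-7-hydroxy-4a,8-dimethyl-1,2,3,4,4a,5,6,7-octahydronaphthalen-2-yl]prop-2-enoate
Product: 18 methyl 2-[(2R,4aR,8aR)-4a,8-dimethyl-1,2,3,4,4a,5,6,8a-octahydronaphthalen-2-yl]prop-2-enoate, via Mitsunobu adduct 15 (not isolated), via sulfonylhydrazine 16 (not isolated), via allylic diazene 17 (not isolated)
Conditions: N′-isopropylidene-2-nitrobenzenesulfonohydrazide (IPNBSH, 1.3 equiv), PPh3, DEAD, THF, 0 → 23 °C; then CF3CH2OH–H2O (1:1), 23 °C
Reagents that add atoms: none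
Why: Myers–Movassaghi reductive 1,3-transposition: Mitsunobu displacement with inversion places nitrogen on the α face, hydrazone hydrolysis and sulfinate loss give the allylic diazene, and its retro-ene loss of N2 delivers hydrogen suprafacially to C5 on the α face, setting the trans ring fusion (8aR) and the C3=C4 alkene.

**Step 9**
Reactants: 18 methyl 2-[(2R,4aR,8aR)-4a,8-dimethyl-1,2,3,4,4a,5,6,8a-octahydronaphthalen-2-yl]prop-2-enoate
Product: 19 methyl 2-[(2R,4aR,8aR)-8-(hydroxymethyl)-4a-methyl-1,2,3,4,4a,5,6,8a-octahydronaphthalen-2-yl]prop-2-enoate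
Conditions: SeO2 (0.3 equiv), t-BuOOH (2 equiv), CH2Cl2, 0 °C → rt
Reagents that add atoms: tert-butyl hydroperoxide, CC(C)(C)OO
Why: SeO2 allylic oxidation (ene reaction then [2,3]-shift) occurs at the more substituted alkene terminus, where the methyl is oxidised in preference to the hindered ring-fusion methine (as in α-pinene to myrtenol), and the electron-poor acrylate is inert.

**Step 10**
Reactants: 20 4-iodophenol; 21 prop-2-enoic acid
Product: 22 (2E)-3-(4-hydroxyphenyl)prop-2-enoic acid
Conditions: Pd(OAc)2 (1 mol%), Et3N (2.5 equiv), DMF, 90 °C; aq HCl work-up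
Reagents that add atoms: none
Why: Mizoroki–Heck arylation of acrylic acid: oxidative addition of the aryl iodide to zerovalent palladium, syn insertion and syn β-hydride elimination give the E-cinnamic acid.

**Step 11**
Reactants: 19 methyl 2-[(2R,4aR,8aR)-8-(hydroxymethyl)-4a-methyl-1,2,3,4,4a,5,6,8a-octahydronaphthalen-2-yl]prop-2-enoate; 22 (2E)-3-(4-hydroxyphenyl)prop-2-enoic acid
Product: 23 methyl 2-[(2R,4aR,8aR)-8-({[(2E)-3-(4-hydroxyphenyl)prop-2-enoyl]oxy}methyl)-4a-methyl-1,2,3,4,4a,5,6,8a-octahydronaphthalen-2-yl]prop-2-enoate (CNP0161949.1)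
Conditions: PPh3, DIAD, THF, 0 °C → rt
Reagents that add atoms: none
Why: Mitsunobu esterification of the primary allylic alcohol engages only the carboxylic acid, which is far more acidic than the phenol, so no phenol protection is needed and no stereocentre is touched.

**Compound list**
1 | 2-methylcyclopentan-1-one (racemic) | CC1CCCC1=O | starting material
2 | trimethyl[(5-methylcyclopent-1-en-1-yl)oxy]silane | CC1CCC=C1O[Si](C)(C)C | intermediate
3 | trimethyl[(2-methylbicyclo[3.1.0]hexan-1-yl)oxy]silane (not isolated) | CC1CCC2CC12O[Si](C)(C)C | intermediate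
4 | 2-methylbicyclo[3.1.0]hexan-1-ol (racemic; both diastereomers) | CC1CCC2CC12O | intermediate
5 | ethynyltrimethylsilane | C#C[Si](C)(C)C | starting material
6 | (5R)-2-methyl-5-[(trimethylsilyl)ethynyl]cyclohexan-1-one (C2 epimer mixture) | CC1CC[C@@H](C#C[Si](C)(C)C)CC1=O | intermediate
7 | pent-1-en-3-one | CCC(=O)C=C | starting material
8 | (5R)-2-methyl-N-[(1R)-1-phenylethyl]-5-[(trimethylsilyl)ethynyl]cyclohexan-1-imine (not isolated) | C[C@@H](N=C1C[C@H](C#C[Si](C)(C)C)CCC1C)c1ccccc1 | intermediate
9 | 1-[(1S,4R)-1-methyl-2-{[(1R)-1-phenylethyl]imino}-4-[(trimethylsilyl)ethynyl]cyclohexyl]pentan-3-one (not isolated) | CCC(=O)CC[C@]1(C)CC[C@@H](C#C[Si](C)(C)C)CC1=N[C@H](C)c1ccccc1 | intermediate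
10 | (2S,5R)-2-methyl-2-(3-oxopentyl)-5-[(trimethylsilyl)ethynyl]cyclohexan-1-one | CCC(=O)CC[C@]1(C)CC[C@@H](C#C[Si](C)(C)C)CC1=O | intermediate
11 | (2S,5R)-5-ethynyl-2-methyl-2-(3-oxopentyl)cyclohexan-1-one (not isolated) | CCC(=O)CC[C@]1(C)CC[C@@H](C#C)CC1=O | intermediate
12 | (4aS,7R)-7-ethynyl-1,4a-dimethyl-4,4a,5,6,7,8-hexahydronaphthalen-2(3H)-one | C#C[C@@H]1CC[C@@]2(C)CCC(=O)C(C)=C2C1 | intermediate
13 | methyl 2-[(2R,4aS)-4a,8-dimethyl-7-oxo-1,2,3,4,4a,5,6,7-octahydronaphthalen-2-yl]prop-2-enoate | C=C(C(=O)OC)[C@@H]1CC[C@@]2(C)CCC(=O)C(C)=C2C1 | intermediate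
14 | methyl 2-[(2R,4aS,7S)-7-hydroxy-4a,8-dimethyl-1,2,3,4,4a,5,6,7-octahydronaphthalen-2-yl]prop-2-enoate | C=C(C(=O)OC)[C@@H]1CC[C@@]2(C)CC[C@H](O)C(C)=C2C1 | intermediate
15 | methyl 2-[(2R,4aS,7R)-4a,8-dimethyl-7-[1-(2-nitrophenylsulfonyl)-2-(propan-2-ylidene)hydrazinyl]-1,2,3,4,4a,5,6,7-octahydronaphthalen-2-yl]prop-2-enoate (not isolated) | C=C(C(=O)OC)[C@@H]1CC[C@@]2(C)CC[C@@H](N(N=C(C)C)S(=O)(=O)c3ccccc3[N+](=O)[O-])C(C)=C2C1 | intermediate
16 | methyl 2-[(2R,4aS,7R)-4a,8-dimethyl-7-[1-(2-nitrophenylsulfonyl)hydrazinyl]-1,2,3,4,4a,5,6,7-octahydronaphthalen-2-yl]prop-2-enoate (not isolated) | C=C(C(=O)OC)[C@@H]1CC[C@@]2(C)CC[C@@H](N(N)S(=O)(=O)c3ccccc3[N+](=O)[O-])C(C)=C2C1 | intermediate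
17 | methyl 2-[(2R,4aS,7R)-7-diazenyl-4a,8-dimethyl-1,2,3,4,4a,5,6,7-octahydronaphthalen-2-yl]prop-2-enoate (not isolated) | C=C(C(=O)OC)[C@@H]1CC[C@@]2(C)CC[C@@H](N=N)C(C)=C2C1 | intermediate
18 | methyl 2-[(2R,4aR,8aR)-4a,8-dimethyl-1,2,3,4,4a,5,6,8a-octahydronaphthalen-2-yl]prop-2-enoate | C=C(C(=O)OC)[C@@H]1CC[C@@]2(C)CCC=C(C)[C@@H]2C1 | intermediate
19 | methyl 2-[(2R,4aR,8aR)-8-(hydroxymethyl)-4a-methyl-1,2,3,4,4a,5,6,8a-octahydronaphthalen-2-yl]prop-2-enoate | C=C(C(=O)OC)[C@@H]1CC[C@@]2(C)CCC=C(CO)[C@@H]2C1 | intermediate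
20 | 4-iodophenol | Oc1ccc(I)cc1 | starting material
21 | prop-2-enoic acid | C=CC(=O)O | starting material
22 | (2E)-3-(4-hydroxyphenyl)prop-2-enoic acid | OC(=O)/C=C/c1ccc(O)cc1 | intermediate
23 | methyl 2-[(2R,4aR,8aR)-8-({[(2E)-3-(4-hydroxyphenyl)prop-2-enoyl]oxy}methyl)-4a-methyl-1,2,3,4,4a,5,6,8a-octahydronaphthalen-2-yl]prop-2-enoate | C=C(C(=O)OC)[C@@H]1CC[C@@]2(C)CCC=C(COC(=O)/C=C/c3ccc(O)cc3)[C@@H]2C1 | target

**Step count**
Total steps: 11. Longest linear sequence: 10 (steps 1–9, then 11; step 10 is the convergent branch).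

**Steps most likely to fail, with fallbacks**

Step 3 (proposed new step). The enantioselectivity of radical capture at an unactivated ring carbon is untested, and external-bond scission or alkyne homocoupling may compete. The fallback keeps the ring enlargement but uses known chemistry and sets out from cyclopropanol 4. FeCl3 in DMF at 0 °C (Saegusa–Ito-type oxidative opening) gives 3-chloro-6-methylcyclohexan-1-one F1, and NaOAc in refluxing MeOH eliminates HCl to give 6-methylcyclohex-2-en-1-one F2. The known nickel-catalysed asymmetric conjugate alkynylation (Ni(acac)2, chiral bis(oxazoline), dimethylaluminium (trimethylsilyl)acetylide made from 5 with n-BuLi and Me2AlCl) then adds the alkyne at the β-carbon under catalyst control. The route is rejoined at compound 6.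

Step 8. The Mitsunobu displacement at the secondary allylic carbinol next to the C4 methyl may give elimination or SN2′ products. The fallback sets out from allylic alcohol 14, which is formylated (acetic formic anhydride, pyridine, 0 °C) to methyl 2-[(2R,4aS,7S)-7-(formyloxy)-4a,8-dimethyl-1,2,3,4,4a,5,6,7-octahydronaphthalen-2-yl]prop-2-enoate F3. Tsuji–Mandai hydrogenolysis (Pd(acac)2 5 mol%, PBu3 5 mol%, THF, rt) ionises the formate with inversion, and after loss of CO2 the hydride passes from palladium on the α face to the more substituted allyl terminus C5. This gives the same trans-fused C3=C4 alkene, and the route is rejoined at compound 18.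

Step 9. Over-oxidation to the enal and competing oxidation at C2 or C5 are possible. The fallback sets out from 18, and mCPBA (CH2Cl2, 0 °C) epoxidises only the electron-rich ring alkene from the α face to give methyl 3α,4α-epoxy-5α-eudesm-11(13)-en-12-oate F4. Diethylaluminium 2,2,6,6-tetramethylpiperidide (toluene, 0 °C) removes a proton from the C15 methyl to give methyl 2-[(2R,4aS,7R,8aR)-7-hydroxy-4a-methyl-8-methylidenedecahydronaphthalen-2-yl]prop-2-enoate F5. Ph3SiOReO3 (2 mol%, Et2O, 0 °C) then effects the 1,3-transposition of the allylic alcohol to the more stable primary alcohol with the endocyclic trisubstituted alkene. The route is rejoined at compound 19.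

**Further compounds**
F1 | step 3 | 3-chloro-6-methylcyclohexan-1-one (racemic; diastereomer mixture) | CC1CCC(Cl)CC1=O
F2 | step 3 | 6-methylcyclohex-2-en-1-one (racemic) | CC1CCC=CC1=O
F3 | step 8 | methyl 2-[(2R,4aS,7S)-7-(formyloxy)-4a,8-dimethyl-1,2,3,4,4a,5,6,7-octahydronaphthalen-2-yl]prop-2-enoate | C=C(C(=O)OC)[C@@H]1CC[C@@]2(C)CC[C@H](OC=O)C(C)=C2C1
F4 | step 9 | methyl 3α,4α-epoxy-5α-eudesm-11(13)-en-12-oate | C=C(C(=O)OC)[C@@H]1CC[C@@]2(C)CC[C@H]3O[C@@]3(C)[C@@H]2C1
F5 | step 9 | methyl 2-[(2R,4aS,7R,8aR)-7-hydroxy-4a-methyl-8-methylidenedecahydronaphthalen-2-yl]prop-2-enoate | C=C(C(=O)OC)[C@@H]1CC[C@@]2(C)CC[C@@H](O)C(=C)[C@@H]2C1
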